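Readings and results were computed with constants of no real substance; scatter was added.

1. Start from 29.6%, the end share: target as a part of target plus isomer of the product A, from the last readings of Monday's and Friday's runs together. Here is what is known and asked:

| flask | substrate | remark | time |
|---|---|---|---|
| Monday's | 10 mM | run made earlier |  |
| Friday's | 15 mM | run made earlier |  |
| flask | 20 mM |  | 15 d |

| run | time / d | target / % | isomer of the product A / % |
|---|---|---|---|
| Monday's | 1.67 | 29.5 | 19.7 |
| Monday's | 3.00 | 22.6 | 27.8 |
| Monday's | 5.00 | 16.8 | 32.8 |
| Monday's | 6.00 | 15.9 | 33.2 |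
| Monday's | 8.00 | 15.2 | 35.0 |
| Monday's | 10.0 | 15.4 | 36.2 |
| Monday's | 12.0 | 15.2 | 35.9 |
| Friday's | 1.04 | 32.2 | 13.1 |
| Friday's | 1.67 | 28.3 | 20.4 |
| Friday's | 2.00 | 26.3 | 21.9 |
| Friday's | 3.00 | 20.5 | 27.0 |
| Friday's | 5.00 | 16.9 | 31.5 |
| Friday's | 8.00 | 15.6 | 34.4 |
| Friday's | 12.0 | 14.5 | 34.9 |

(readings scatter by 0.5 percentage points)



1. share of target in target plus isomer of the product A at 30 min
2. share of target in target plus isomer of the product A at 15 d
3. which of target and isomer of the product A there is more of at 15 d

2. Take the first rung, the earliest reading. At 1.04 d in Friday's run the share of target reads 71.1%. The early time 30 min lies before any reading, so I claim for the new flask no more than a share above that.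

3. Climb to the days after. In Friday's run the excess of the share over the end share shrinks with a half-life reading 1.34 d, and isomer of the product A overtakes target between 2.00 d and 3.00 d.

4. Reach the last rung of the readings. From 8.00 d both of Monday's columns change little. Take the way from target to isomer of the product A and the way back as balanced, divide one rate by the other, and time drops out: this is thermodynamic control. The last share reads 29.7% in Monday's run at 10 mM and 29.4% in Friday's run at 15 mM.

5. Commit for the flask at 20 mM. Because 1.34 d is short against 15 d, I put its share at 15 d at 29.6%, with more isomer of the product A.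

The forecast gives 99% at 30 min, 29.5% at 15 d and more isomer of the product A, holding that “the target forms first and the isomer comes from it”.

The flask gives 91.2% at 30 min and 29.5% at 15 d, with 34.0% isomer of the product A against 14.2% target.

    substrate ⇌ target (K = 1.54, k = 7.72 × 10⁻⁴ min⁻¹)
    2 substrate → self-condensation product (k = 0.00292 L mol⁻¹ min⁻¹)
    target ⇌ isomer of the product B (K = 2.21, k = 3.58 × 10⁻⁴ min⁻¹)
    substrate ⇌ isomer of the product A (K = 3.70, k = 7.08 × 10⁻⁵ min⁻¹)
    target ⇌ isomer of the product A (k = 2.08 × 10⁻⁴ min⁻¹)

At the start, substrate passes to target 11 times as fast as to isomer of the product A, forward rates alone. Now use the end share on the neighbour charged with 5.0 mM: at 15 d that flask holds 15.5% target, so the end share puts its isomer of the product A at 36.9%, and that flask holds 36.8%.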